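Once the feed has stopped, partner minus substrate stays at the difference of the charges, 0.100 M per starting volume in this flask, provided substrate and partner are taken up one for one. That proviso is my own assumption.

| setting | oak | flask |
|---|---|---|
| substrate | 0.50 M (fed, over 8.0 min) | 0.50 M (fed, over 8.0 min) |
| partner | 0.60 M | 0.600 M |
| remark | the very flask that is asked about, followed so far; the fed solution adds 1.0 times the starting volume | the fed solution adds 1.0 times the starting volume |
| time |  | 25 min |

- oak (time / min: intermediate / %, target / %): 0.833: 0.9, 0; 1.50: 0.8, 0; 2.50: 2.7, 0.4; 3.00: 3.7, 0.2; 4.00: 5.7, 1.3; 5.00: 8.0, 1.5

(readings scatter by 0.3 percentage points)

- every charge counts on the volume at the start, and the solution that is fed holds the whole dose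
- percentages count the whole charge, also what has not yet gone in

* the moment within 25 min at which there is most intermediate
* the amount of intermediate, in percent of the substrate charged, at that time
* earliest time at which at least nineteen twentieths of that best amount are there, in min
* latest time at which they still are, in min

Which number must you know well? The charges and the dosing time are set by the recipe, so I take them as exact. The doubt sits in the uptake constant, a second-order rate constant read from intermediate plus target. The relative error of that sum is what passes on: 13.7% at 2.50 min, but 4.47% at 5.00 min. Use the last reading.

While the feed runs, the substrate fed and the volume both grow in step with time. With u the fraction fed, partner held at its charge and nothing coming back, which is again my assumption, the rate integrates in closed form: the fraction taken up is the constant times partner times dosing time, multiplied by the difference between u and the natural logarithm of one plus u. The oak run gives 0.142 M⁻¹ min⁻¹ for the uptake constant, substrate taken up per minute per molar of partner and of substrate.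

By my reckoning, 84.0% of the partner stands at the end of the feed. After it, at twice the starting volume and with nothing coming back, my reckoning has the logarithm of partner over substrate climb in a straight line, its slope the constant times the difference over the volume. Substrate left at 25 min comes to 49.1%, and the error above moves that by 1.2 percentage points. The readings show no peak yet, so I give none.

The forecast differs: it lets intermediate take a second partner, noting “that second step is an assumption”. It gives 23.2% at 25 min, with the window from 17.2 min to 25 min.

The flask gives 14.4% at 13.1 min, with the window from 9.81 min to 18.8 min.

    substrate + partner ⇌ intermediate (K = 3.00 M⁻¹, k = 0.00340 M⁻¹ s⁻¹)
    intermediate ⇌ target (K = 1.60, k = 0.00200 s⁻¹)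
    intermediate → side product (k = 0.00120 s⁻¹)

Substrate left in this flask at 25.0 min is 50.6% against the reckoned 49.1%. The half-life of intermediate by the forward step into target alone is 5.8 min, and by the step into side product alone 9.6 min, each shorter than the 25 min allowed . At that limit this flask has 12.5% of the substrate charged as intermediate, 16.9% as target and 20.0% as side product. In a neighbour flask with 2.0 M of substrate, the other charges and the time as in this flask, partner at 0.300 equiv is the limiting reagent; the same constant and balance reckon 72.4% of its substrate left at the limit, and that neighbour flask has 73.7% left.

The earlier runs and the new flask stem from a simulated flask with made-up constants.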